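**Strategy**

The route rests on disconnecting the bond between the vinylic CH of the side-chain olefin and the CH2 attached to C5 of the furanone. One operation joins three components around this olefin: a bicyclic alkylmagnesium bromide made from sclareolide, the magnesium alkoxide of propargyl alcohol and methyl (R)-glycidate. Copper-catalysed anti-carbomagnesiation builds the trisubstituted olefin with the allylic CH2OH held cis to the metal in an oxamagnesacycle, which then opens the epoxide at its CH2. The step exploits the cis relation of the hydroxymethyl group and the new CH2 on the side-chain C=C, and the ring oxygen O1 on C5, which is the epoxide oxygen. A tetronic acid then completes the furanone.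

Key step: step 4

Remark: Dec stands for the (4aS,8aS)-2,5,5,8a-tetramethyl-3,4,4a,5,6,7,8,8a-octahydronaphthalen-1-yl group (rings A and B with the tetrasubstituted C=C, natural drimane series as the SMILES requires); the furanone is numbered O1, C2(=O), C3, C4, C5; magnesium species are drawn as monomers.

**Route**

Step 1
Reactants: 1 (+)-sclareolide
Product: 2 methyl 2-(Dec)acetate
Conditions: conc. H2SO4, MeOH, 65 °C
Reagents that add atoms: methanol, CO
Why: Acid-catalysed lactone methanolysis with ionisation at the tertiary C–O bond, E1 elimination and Fischer esterification should, under equilibrating conditions, give mainly the tetrasubstituted ring olefin, and the two ring-fusion stereocentres are not touched.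

Step 2
Reactants: 2 methyl 2-(Dec)acetate
Product: 3 2-(Dec)ethan-1-ol
Conditions: LiAlH4, THF, 0 °C; then H2O, aq. NaOH
Reagents that add atoms: none
Why: LiAlH4 reduction of the ester to the primary alcohol, which should leave the isolated tetrasubstituted olefin untouched.

Step 3
Reactants: 3 2-(Dec)ethan-1-ol
Product: 4 (4aS,8aS)-1-(2-bromoethyl)-2,5,5,8a-tetramethyl-3,4,4a,5,6,7,8,8a-octahydronaphthalene
Conditions: CBr4, PPh3, CH2Cl2, 0 °C
Reagents that add atoms: carbon tetrabromide, BrC(Br)(Br)Br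
Why: Appel reaction: SN2 displacement of the oxyphosphonium group by bromide at the unhindered primary carbon, with no acid that could move the olefin.

Step 4
Reactants: 4 (4aS,8aS)-1-(2-bromoethyl)-2,5,5,8a-tetramethyl-3,4,4a,5,6,7,8,8a-octahydronaphthalene; 5 prop-2-yn-1-ol; 6 methyl (2R)-oxirane-2-carboxylate
Product: 10 methyl (2R,4Z)-2-hydroxy-5-(hydroxymethyl)-7-(Dec)hept-4-enoate, via chloromagnesium prop-2-yn-1-olate 7 (not isolated), via 2-(Dec)ethylmagnesium bromide 8 (not isolated), via oxamagnesacycle 9 (not isolated)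
Conditions: Mg, THF, 45 °C (4 to 8); 5 + t-BuMgCl (1.0 equiv), THF, 0 °C (gives 7, used in excess); 8 + 7, CuI (10 mol%), THF, −10 to 23 °C; then 6, CuI (10 mol%), −40 to −20 °C; aq. NH4Cl
Reagents that add atoms: none
Why: The alkoxide 7 directs CuI-catalysed anti-carbomagnesiation by 8: the alkyl group goes to the internal alkyne carbon and magnesium to the terminal carbon on the side of the CH2O group, so the transient five-membered oxamagnesacycle 9 (closed by O–Mg chelation, the only ring formed, and lost on work-up) fixes the hydroxymethyl group cis to the carbon–metal bond. Transmetalation to copper and SN2 attack of the alkenyl carbon on the unsubstituted CH2 of 6 should proceed with retention of olefin geometry and create the bond between the vinylic CH and the CH2 next to the carbinol. The closest known reactions are the copper-catalysed anti-addition of Grignard reagents to propargyl alcohol with electrophilic trapping, and the CuI-catalysed opening of glycidic esters by alkenylmagnesium halides to α-hydroxy esters. No stereocentre is created: the (R)-carbinol is the untouched C2 of 6, and the (Z)-olefin is controlled by the chelate. The step needs alkyl delivery to the internal carbon (secured by the alkoxide), attack at the epoxide CH2 and not at the ester carbonyl (secured by copper catalysis at low temperature and the activated, unhindered terminus), and full use of 8 (secured by an excess of cheap 7).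

Step 5
Reactants: 10 methyl (2R,4Z)-2-hydroxy-5-(hydroxymethyl)-7-(Dec)hept-4-enoate
Product: 12 (5R)-4-hydroxy-5-[(2Z)-3-(hydroxymethyl)-5-(Dec)pent-2-en-1-yl]furan-2(5H)-one, via hydroxy keto ester 11 (not isolated)
Conditions: LiN(SiMe3)2 (6 equiv), MeOAc (5 equiv), THF, −78 to −20 °C; then MeOH, 23 °C; 1 M HCl work-up
Reagents that add atoms: methyl acetate, COC(C)=O
Why: Crossed Claisen condensation of the lithium enolate of methyl acetate with the methyl ester of 10 (the excess base takes up both hydroxyl protons and the acidic product), followed by 5-exo-trig lactonisation of the C4 alkoxide onto the new ester, should give the tetronic acid, and the carbinol centre, held as its alkoxide, should not enolise.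

Step 6
Reactants: 12 (5R)-4-hydroxy-5-[(2Z)-3-(hydroxymethyl)-5-(Dec)pent-2-en-1-yl]furan-2(5H)-one
Product: 13 (2R)-2-[(2Z)-3-(hydroxymethyl)-5-(Dec)pent-2-en-1-yl]-5-oxo-2,5-dihydrofuran-3-yl trifluoromethanesulfonate
Conditions: PhNTf2 (1.1 equiv), Et3N, CH2Cl2, 0 °C
Reagents that add atoms: N-phenylbis(trifluoromethanesulfonimide), O=S(=O)(N(c1ccccc1)S(=O)(=O)C(F)(F)F)C(F)(F)F
Why: Enol triflate formation: Et3N ionises only the acidic tetronic enol, whose anion takes the triflyl group from the mild donor PhNTf2, while the neutral primary alcohol should not react.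

Step 7
Reactants: 13 (2R)-2-[(2Z)-3-(hydroxymethyl)-5-(Dec)pent-2-en-1-yl]-5-oxo-2,5-dihydrofuran-3-yl trifluoromethanesulfonate
Product: 14 16-epi-luffarin L, (5R)-4-(hydroxymethyl)-5-[(2Z)-3-(hydroxymethyl)-5-(Dec)pent-2-en-1-yl]furan-2(5H)-one
Conditions: Bu3SnCH2OH, Pd(PPh3)4 (5 mol%), LiCl, 1,4-dioxane, 90 °C
Reagents that add atoms: (tributylstannyl)methanol, CCCC[Sn](CCCC)(CCCC)CO
Why: Stille coupling: oxidative addition of zerovalent palladium into the vinyl C–OTf bond, transfer of the hydroxymethyl group from tin (assisted by LiCl) and reductive elimination should install the CH2OH under neutral conditions that spare the C5 stereocentre and the free alcohols.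

**Compound list**

1 | (+)-sclareolide, (3aR,5aS,9aS,9bR)-3a,6,6,9a-tetramethyldecahydronaphtho[2,1-b]furan-2(1H)-one | C[C@@]12CC[C@H]3C(C)(C)CCC[C@]3(C)[C@H]1CC(=O)O2 | starting material
2 | methyl 2-[(4aS,8aS)-2,5,5,8a-tetramethyl-3,4,4a,5,6,7,8,8a-octahydronaphthalen-1-yl]acetate | CC1=C(CC(=O)OC)[C@@]2(C)CCCC(C)(C)[C@@H]2CC1 | intermediate
3 | 2-(Dec)ethan-1-ol | CC1=C(CCO)[C@@]2(C)CCCC(C)(C)[C@@H]2CC1 | intermediate
4 | (4aS,8aS)-1-(2-bromoethyl)-2,5,5,8a-tetramethyl-3,4,4a,5,6,7,8,8a-octahydronaphthalene | CC1=C(CCBr)[C@@]2(C)CCCC(C)(C)[C@@H]2CC1 | intermediate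
5 | prop-2-yn-1-ol (propargyl alcohol) | C#CCO | starting material
6 | methyl (2R)-oxirane-2-carboxylate (methyl (R)-glycidate) | COC(=O)[C@H]1CO1 | starting material
7 | chloromagnesium prop-2-yn-1-olate | C#CCO[Mg]Cl | intermediate (not isolated)
8 | 2-(Dec)ethylmagnesium bromide | CC1=C(CC[Mg]Br)[C@@]2(C)CCCC(C)(C)[C@@H]2CC1 | intermediate (not isolated)
9 | 4-[2-(Dec)ethyl]-2,5-dihydro-1,2-oxamagnesole (chelated (Z)-alkenylmagnesium alkoxide) | CC1=C(CCC3=C[Mg]OC3)[C@@]2(C)CCCC(C)(C)[C@@H]2CC1 | intermediate (not isolated)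
10 | methyl (2R,4Z)-2-hydroxy-5-(hydroxymethyl)-7-(Dec)hept-4-enoate | CC1=C(CC/C(=C/C[C@@H](O)C(=O)OC)CO)[C@@]2(C)CCCC(C)(C)[C@@H]2CC1 | intermediate
11 | methyl (4R,6Z)-4-hydroxy-7-(hydroxymethyl)-3-oxo-9-(Dec)non-6-enoate | CC1=C(CC/C(=C/C[C@@H](O)C(=O)CC(=O)OC)CO)[C@@]2(C)CCCC(C)(C)[C@@H]2CC1 | intermediate (not isolated)
12 | (5R)-4-hydroxy-5-[(2Z)-3-(hydroxymethyl)-5-(Dec)pent-2-en-1-yl]furan-2(5H)-one | CC1=C(CC/C(=C/C[C@H]2OC(=O)C=C2O)CO)[C@@]2(C)CCCC(C)(C)[C@@H]2CC1 | intermediate
13 | (2R)-2-[(2Z)-3-(hydroxymethyl)-5-(Dec)pent-2-en-1-yl]-5-oxo-2,5-dihydrofuran-3-yl trifluoromethanesulfonate | CC1=C(CC/C(=C/C[C@H]2OC(=O)C=C2OS(=O)(=O)C(F)(F)F)CO)[C@@]2(C)CCCC(C)(C)[C@@H]2CC1 | intermediate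
14 | 16-epi-luffarin L, (5R)-4-(hydroxymethyl)-5-[(2Z)-3-(hydroxymethyl)-5-(Dec)pent-2-en-1-yl]furan-2(5H)-one | CC1=C(CC/C(=C/C[C@H]2OC(=O)C=C2CO)CO)[C@@]2(C)CCCC(C)(C)[C@@H]2CC1 | target

**Step count and risks**

Total steps: 7. Longest linear sequence: 7 (1 to 14); 5 and 6 are commercial and enter at step 4.

Steps most likely to fail:

Step 4. The Grignard reagent 8 may be lost by deprotonating the acetylenic C–H of 7. The chelated alkenylmagnesium 9 may open the epoxide only sluggishly, and at the higher temperature then needed it may add to the ester carbonyl of 6. The fallback separates the two events; it sets out from 4 and comes back at 10. As in step 4, 8 is added to an excess of 7 with CuI, but 9 is quenched with I2 to give (2Z)-3-iodo-2-[2-(Dec)ethyl]prop-2-en-1-ol F1. TBSCl and imidazole in DMF give tert-butyl({(2Z)-3-iodo-2-[2-(Dec)ethyl]prop-2-en-1-yl}oxy)dimethylsilane F2. Iodine–magnesium exchange with i-PrMgCl·LiCl in THF (0 to 23 °C) gives the non-chelated {(1Z)-3-[(tert-butyldimethylsilyl)oxy]-2-[2-(Dec)ethyl]prop-1-en-1-yl}magnesium chloride F3. With CuI (10 mol%) at −40 °C this should open 6 at its CH2 to give methyl (2R,4Z)-5-{[(tert-butyldimethylsilyl)oxy]methyl}-2-hydroxy-7-(Dec)hept-4-enoate F4. HF·pyridine in THF at 0 °C removes the silyl group and returns 10.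

Step 5. The Claisen condensation may stall at the ester that is deactivated by the neighbouring alkoxide, the acetate enolate may self-condense, and lactonisation of 11 may stay incomplete. The fallback replaces the intermolecular condensation by an intramolecular one; it sets out from 10 and comes back at 12. Ac2O, pyridine and DMAP acetylate both hydroxyls to give methyl (2R,4Z)-2-acetoxy-5-(acetoxymethyl)-7-(Dec)hept-4-enoate F5. Dieckmann cyclisation of the α-acetoxy ester (LiN(SiMe3)2, THF, −78 to 0 °C) should give (2Z)-2-[2-(Dec)ethyl]-4-[(2R)-3-hydroxy-5-oxo-2,5-dihydrofuran-2-yl]but-2-en-1-yl acetate F6. K2CO3 in MeOH then cleaves the allylic acetate, the tetronate anion being inert to it, and returns 12.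

Step 1. Equilibration may stop short and leave the trisubstituted and exocyclic olefin isomers, which are hard to separate, and the lactone may re-close. The fallback removes the carboxyl group before the olefin is made; it sets out from 1 and comes back at 3. LiAlH4 in THF reduces 1 to (1R,2R,4aS,8aS)-1-(2-hydroxyethyl)-2,5,5,8a-tetramethyldecahydronaphthalen-2-ol F7. Ac2O and pyridine acetylate only the primary hydroxyl to give 2-[(1R,2R,4aS,8aS)-2-hydroxy-2,5,5,8a-tetramethyldecahydronaphthalen-1-yl]ethyl acetate F8. TsOH·H2O (cat.) in toluene at 80 °C dehydrates the tertiary alcohol and equilibrates the olefin to the tetrasubstituted isomer 2-(Dec)ethyl acetate F9, with no free hydroxyl or carboxyl left to close a ring. K2CO3 in MeOH returns 3.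

Further compounds
F1 | step 4 | (2Z)-3-iodo-2-[2-(Dec)ethyl]prop-2-en-1-ol | CC1=C(CC/C(=C/I)CO)[C@@]2(C)CCCC(C)(C)[C@@H]2CC1
F2 | step 4 | tert-butyl({(2Z)-3-iodo-2-[2-(Dec)ethyl]prop-2-en-1-yl}oxy)dimethylsilane | CC1=C(CC/C(=C/I)CO[Si](C)(C)C(C)(C)C)[C@@]2(C)CCCC(C)(C)[C@@H]2CC1
F3 | step 4 | {(1Z)-3-[(tert-butyldimethylsilyl)oxy]-2-[2-(Dec)ethyl]prop-1-en-1-yl}magnesium chloride | CC1=C(CC/C(=C/[Mg]Cl)CO[Si](C)(C)C(C)(C)C)[C@@]2(C)CCCC(C)(C)[C@@H]2CC1
F4 | step 4 | methyl (2R,4Z)-5-{[(tert-butyldimethylsilyl)oxy]methyl}-2-hydroxy-7-(Dec)hept-4-enoate | CC1=C(CC/C(=C/C[C@@H](O)C(=O)OC)CO[Si](C)(C)C(C)(C)C)[C@@]2(C)CCCC(C)(C)[C@@H]2CC1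
F5 | step 5 | methyl (2R,4Z)-2-acetoxy-5-(acetoxymethyl)-7-(Dec)hept-4-enoate | CC1=C(CC/C(=C/C[C@@H](OC(C)=O)C(=O)OC)COC(C)=O)[C@@]2(C)CCCC(C)(C)[C@@H]2CC1
F6 | step 5 | (2Z)-2-[2-(Dec)ethyl]-4-[(2R)-3-hydroxy-5-oxo-2,5-dihydrofuran-2-yl]but-2-en-1-yl acetate | CC1=C(CC/C(=C/C[C@H]2OC(=O)C=C2O)COC(C)=O)[C@@]2(C)CCCC(C)(C)[C@@H]2CC1
F7 | step 1 | (1R,2R,4aS,8aS)-1-(2-hydroxyethyl)-2,5,5,8a-tetramethyldecahydronaphthalen-2-ol | C[C@@]1(O)CC[C@H]2C(C)(C)CCC[C@]2(C)[C@H]1CCO
F8 | step 1 | 2-[(1R,2R,4aS,8aS)-2-hydroxy-2,5,5,8a-tetramethyldecahydronaphthalen-1-yl]ethyl acetate | C[C@@]1(O)CC[C@H]2C(C)(C)CCC[C@]2(C)[C@H]1CCOC(C)=O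
F9 | step 1 | 2-(Dec)ethyl acetate | CC1=C(CCOC(C)=O)[C@@]2(C)CCCC(C)(C)[C@@H]2CC1
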